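The lactone is assembled by trans-alkylation of a β-benzyl butyrolactone enolate (ring B arm, keto-alcohol masked as a diol acetonide) with a benzylic bromide that carries the dihydrobenzofuran. Everything rests on building that heterocycle by joining C2 to C3: C2 is a benzylic ether carbon between O1 and guaiacyl ring D, C3 sits on ring C and bears the hydroxymethyl carbon. The precursor is therefore open-chain: a ring-C aryl diazoacetate next to the ring-D benzyl ether of the ring-C phenol. A chiral dirhodium carboxylate makes the carbene, which inserts into the OCH2 C–H, closing the five-membered ring and fixing C2; base equilibration in the same flask sets trans C3.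

Key step: step 15

Remark: rings are lettered A (aroyl guaiacyl ring), B (ring on the lactone C4 benzyl), C (benzo ring of the dihydrobenzofuran) and D (its 2-aryl ring), and O1/C2/C3/C3a/C7a are benzofuran locants. The ligand enantiomers named in steps 3 and 15 are assumed to be those that deliver the R succinate and the 2S ether carbon; the mirror-image ligand is taken if the sense proves opposite.

**Left-hand fragment (steps 1–10)**

Step 1
Reactants: 1 5-bromovanillin (3-bromo-4-hydroxy-5-methoxybenzaldehyde)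
Product: 2 4-(benzyloxy)-3-bromo-5-methoxybenzaldehyde
Conditions: BnBr, K2CO3, DMF, rt
Reagents that add atoms: benzyl bromide, BrCc1ccccc1
Why: Williamson ether synthesis, in which the acidic phenoxide of 1 is the only nucleophile and is benzylated by SN2 displacement.

Step 2
Reactants: 2 4-(benzyloxy)-3-bromo-5-methoxybenzaldehyde; 3 dimethyl succinate
Product: 4 (E)-4-[4-(benzyloxy)-3-bromo-5-methoxyphenyl]-3-(methoxycarbonyl)but-3-enoic acid
Conditions: NaOMe, MeOH, reflux; then aq. HCl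
Reagents that add atoms: none
Why: Stobbe condensation, in which the succinate enolate adds to the aldehyde, the alkoxide lactonises onto the distal ester and E1cB opening of that paraconate gives the E half-ester with the free acid on the CH2 arm.

Step 3
Reactants: 4 (E)-4-[4-(benzyloxy)-3-bromo-5-methoxyphenyl]-3-(methoxycarbonyl)but-3-enoic acid
Product: 5 (3R)-4-[4-(benzyloxy)-3-bromo-5-methoxyphenyl]-3-(methoxycarbonyl)butanoic acid
Conditions: H2 (1–5 atm), [Rh(cod)2]BF4 (1 mol %), (4S,5S)-MOD-DIOP (1.2 mol %), Et3N (10 mol %), MeOH, rt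
Reagents that add atoms: none
Why: Rhodium-catalysed asymmetric hydrogenation of an arylidenesuccinic half-ester, in which carboxylate and alkene chelate the cationic rhodium–diphosphine and the chiral ligand delivers H2 to one alkene face to set the R stereocenter, while the homogeneous catalyst leaves the aryl bromide and the benzyl ether alone.

Step 4
Reactants: 5 (3R)-4-[4-(benzyloxy)-3-bromo-5-methoxyphenyl]-3-(methoxycarbonyl)butanoic acid
Product: 7 (4R)-4-[4-(benzyloxy)-3-bromo-5-methoxybenzyl]dihydrofuran-2(3H)-one, via hydroxy acid 6 (not isolated)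
Conditions: LiBH4 (2.5 equiv), THF, 0 °C to rt; then 2 M HCl, rt
Reagents that add atoms: none
Why: Chemoselective borohydride reduction, in which LiBH4 reduces the methyl ester but not the lithium carboxylate, and acidification lactonises the γ-hydroxy acid without touching the stereocenter.

Step 5
Reactants: 7 (4R)-4-[4-(benzyloxy)-3-bromo-5-methoxybenzyl]dihydrofuran-2(3H)-one; 8 (2-tert-butoxy-2-oxoethyl)zinc bromide
Product: 9 tert-butyl 2-[2-(benzyloxy)-3-methoxy-5-{[(3R)-5-oxooxolan-3-yl]methyl}phenyl]acetate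
Conditions: Pd(dba)2 (2 mol %), P(t-Bu)3 (2 mol %), THF, rt to 50 °C
Reagents that add atoms: none
Why: Reformatsky–Negishi α-arylation (oxidative addition of zerovalent palladium to C–Br, transmetalation of the zinc ester enolate, reductive elimination), whose weakly basic zinc enolate neither attacks nor enolises the lactone.

Step 6
Reactants: 9 tert-butyl 2-[2-(benzyloxy)-3-methoxy-5-{[(3R)-5-oxooxolan-3-yl]methyl}phenyl]acetate
Product: 10 2-[2-(benzyloxy)-3-methoxy-5-{[(3R)-5-oxooxolan-3-yl]methyl}phenyl]acetic acid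
Conditions: TFA/CH2Cl2 (1:3), 0 °C to rt
Reagents that add atoms: none
Why: Acidolysis of the tert-butyl ester by loss of the tert-butyl cation as isobutene, under which the lactone and the aryl benzyl ether should persist.

Step 7
Reactants: 10 2-[2-(benzyloxy)-3-methoxy-5-{[(3R)-5-oxooxolan-3-yl]methyl}phenyl]acetic acid; 11 (R)-4-benzyl-1,3-oxazolidin-2-one
Product: 13 (4R)-4-benzyl-3-{[2-(benzyloxy)-3-methoxy-5-{[(3R)-5-oxooxolan-3-yl]methyl}phenyl]acetyl}-1,3-oxazolidin-2-one, via mixed pivalic anhydride 12 (not isolated)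
Conditions: t-BuCOCl, Et3N, THF, −20 °C; then 11, LiCl, rt
Reagents that add atoms: pivaloyl chloride, CC(C)(C)C(=O)Cl (its atoms stay only in intermediate 12)
Why: Mixed-anhydride N-acylation of the oxazolidinone under LiCl/Et3N activation, which needs no strong base and so leaves the lactone intact.

Step 8
Reactants: 13 (4R)-4-benzyl-3-{[2-(benzyloxy)-3-methoxy-5-{[(3R)-5-oxooxolan-3-yl]methyl}phenyl]acetyl}-1,3-oxazolidin-2-one; 14 4-(benzyloxy)-3-methoxybenzaldehyde
Product: 16 (4R)-4-benzyl-3-[(2R,3R)-3-[4-(benzyloxy)-3-methoxyphenyl]-2-[2-(benzyloxy)-3-methoxy-5-{[(3R)-5-oxooxolan-3-yl]methyl}phenyl]-3-hydroxypropanoyl]-1,3-oxazolidin-2-one, via Z boron enolate 15 (not isolated)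
Conditions: Bu2BOTf, i-Pr2NEt, CH2Cl2, −78 to 0 °C; then 14, −78 to 0 °C; pH 7 buffer, MeOH, 30% H2O2
Reagents that add atoms: dibutylboron triflate, CCCCB(CCCC)OS(=O)(=O)C(F)(F)F (boron and butyl groups stay only in intermediate 15)
Why: Evans syn-aldol reaction, in which the Z boron enolate reacts through a closed chair transition state on the face away from the auxiliary benzyl group, setting the aryl-bearing carbon 2R (the later S carbon next to the ketone) and the carbinol syn, while soft enolisation spares the lactone.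

Step 9
Reactants: 16 (4R)-4-benzyl-3-[(2R,3R)-3-[4-(benzyloxy)-3-methoxyphenyl]-2-[2-(benzyloxy)-3-methoxy-5-{[(3R)-5-oxooxolan-3-yl]methyl}phenyl]-3-hydroxypropanoyl]-1,3-oxazolidin-2-one
Product: 17 (4R)-4-{4-(benzyloxy)-3-[(1R,2S)-1-[4-(benzyloxy)-3-methoxyphenyl]-1,3-dihydroxypropan-2-yl]-5-methoxybenzyl}dihydrofuran-2(3H)-one
Conditions: NaBH4, THF/H2O (4:1), 0 °C to rt
Reagents that add atoms: none
Why: Reductive cleavage of the N-acyl oxazolidinone by borohydride, which attacks the activated imide carbonyl far faster than the γ-lactone and leaves both new stereocenters untouched (the descriptor at C2 changes to S only through priorities).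

Step 10
Reactants: 17 (4R)-4-{4-(benzyloxy)-3-[(1R,2S)-1-[4-(benzyloxy)-3-methoxyphenyl]-1,3-dihydroxypropan-2-yl]-5-methoxybenzyl}dihydrofuran-2(3H)-one
Product: 18 (4R)-4-{4-(benzyloxy)-3-[(4R,5S)-4-[4-(benzyloxy)-3-methoxyphenyl]-2,2-dimethyl-1,3-dioxan-5-yl]-5-methoxybenzyl}dihydrofuran-2(3H)-one
Conditions: Me2C(OMe)2, PPTS (cat.), CH2Cl2, rt
Reagents that add atoms: 2,2-dimethoxypropane, COC(C)(C)OC
Why: Acid-catalysed transketalisation ties the 1,3-diol up as a dioxane, keeping the future ketone at the alcohol level so that no acidic α-aryl carbonyl proton is present in step 19.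

**Right-hand fragment (steps 11–18)**

Step 11
Reactants: 19 5-iodovanillin (4-hydroxy-3-iodo-5-methoxybenzaldehyde); 20 4-(benzyloxy)-3-methoxybenzyl alcohol
Product: 21 4-{[4-(benzyloxy)-3-methoxybenzyl]oxy}-3-iodo-5-methoxybenzaldehyde
Conditions: PPh3, DIAD, THF, 0 °C to rt
Reagents that add atoms: none
Why: Mitsunobu etherification, in which the acidic phenol of 19 displaces the activated primary benzylic oxyphosphonium of 20 by SN2.

Step 12
Reactants: 21 4-{[4-(benzyloxy)-3-methoxybenzyl]oxy}-3-iodo-5-methoxybenzaldehyde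
Product: 22 (4-{[4-(benzyloxy)-3-methoxybenzyl]oxy}-3-iodo-5-methoxyphenyl)methanol
Conditions: NaBH4, MeOH/THF, 0 °C
Reagents that add atoms: none
Why: Borohydride reduction of the aldehyde, with aryl iodide and ethers inert.

Step 13
Reactants: 22 (4-{[4-(benzyloxy)-3-methoxybenzyl]oxy}-3-iodo-5-methoxyphenyl)methanol
Product: 23 tert-butyl[(4-{[4-(benzyloxy)-3-methoxybenzyl]oxy}-3-iodo-5-methoxyphenyl)methoxy]dimethylsilane
Conditions: TBSCl, imidazole, DMF, rt
Reagents that add atoms: tert-butyldimethylsilyl chloride, CC(C)(C)[Si](C)(C)Cl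
Why: Silylation masks the hydroxyl, which would otherwise trap the carbene of step 15 by O–H insertion, as a latent benzylic leaving group.

Step 14
Reactants: 23 tert-butyl[(4-{[4-(benzyloxy)-3-methoxybenzyl]oxy}-3-iodo-5-methoxyphenyl)methoxy]dimethylsilane; 24 ethyl diazoacetate
Product: 25 ethyl 2-(2-{[4-(benzyloxy)-3-methoxybenzyl]oxy}-5-{[(tert-butyldimethylsilyl)oxy]methyl}-3-methoxyphenyl)-2-diazoacetate
Conditions: Pd(PPh3)4 (5 mol %), Ag2CO3 (0.5 equiv), Et3N, toluene, rt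
Reagents that add atoms: none
Why: Palladium/silver-mediated cross-coupling of an aryl iodide with an acceptor diazo compound, in which zerovalent palladium adds to C–I, silver carbonate and Et3N deliver the deprotonated diazoacetate to palladium, and reductive elimination forms the aryl–C bond with the diazo group retained.

Step 15
Reactants: 25 ethyl 2-(2-{[4-(benzyloxy)-3-methoxybenzyl]oxy}-5-{[(tert-butyldimethylsilyl)oxy]methyl}-3-methoxyphenyl)-2-diazoacetate
Product: 27 ethyl (2S,3S)-2-[4-(benzyloxy)-3-methoxyphenyl]-5-{[(tert-butyldimethylsilyl)oxy]methyl}-7-methoxy-2,3-dihydro-1-benzofuran-3-carboxylate, via cis ester 26 (not isolated)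
Conditions: dirhodium tetrakis[N-phthaloyl-(R)-tert-leucinate], Rh2(R-PTTL)4 (1 mol %), toluene, −60 °C, slow addition of 25; then NaOEt (0.3 equiv), EtOH, 0 °C to rt
Reagents that add atoms: none
Why: The dirhodium tetracarboxylate (divalent rhodium) expels N2 from 25 to give a rhodium-bound donor/acceptor carbene at the future C3, which inserts through a concerted, hydride-transfer-like three-centre transition state into one C–H of the ether CH2 (the future C2) lying 1,5 to it, forming the C2–C3 bond. The closest known reaction type is the enantioselective dirhodium-carboxylate-catalysed intramolecular C–H insertion of 2-(benzyloxy)phenyl diazoacetates to cis-2-aryl-2,3-dihydrobenzofuran-3-carboxylates. The ring O1–C2–C3–C3a–C7a closes by 1,5-C–H insertion through a five-membered cyclic transition state, with C3 as the carbene carbon and C2 as the inserted sp3 carbon. C2 is set S by the catalyst, whose chiral carboxylate pocket selects one of the two enantiotopic OCH2 hydrogens; C3 forms cis under kinetic control (26) and is then turned trans (3S in 27) by ethoxide equilibration through the ester enolate, the 2-aryl group holding the ester on the opposite face. The step needs site selectivity for this C–H over attack on electron-rich ring D, over the remote benzyl and silyloxymethyl CH2 groups and over carbene dimerisation; this is secured by the 1,5 geometry, the double activation of the C–H by O1 and ring D, low temperature and slow addition.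

Step 16
Reactants: 27 ethyl (2S,3S)-2-[4-(benzyloxy)-3-methoxyphenyl]-5-{[(tert-butyldimethylsilyl)oxy]methyl}-7-methoxy-2,3-dihydro-1-benzofuran-3-carboxylate
Product: 28 [(2S,3R)-2-[4-(benzyloxy)-3-methoxyphenyl]-5-{[(tert-butyldimethylsilyl)oxy]methyl}-7-methoxy-2,3-dihydro-1-benzofuran-3-yl]methanol
Conditions: LiAlH4, THF, 0 °C
Reagents that add atoms: none
Why: Hydride reduction of the ester to the hydroxymethyl group, after which C3 is no longer epimerisable (its descriptor changes to R only through priorities).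

Step 17
Reactants: 28 [(2S,3R)-2-[4-(benzyloxy)-3-methoxyphenyl]-5-{[(tert-butyldimethylsilyl)oxy]methyl}-7-methoxy-2,3-dihydro-1-benzofuran-3-yl]methanol
Product: 29 tert-butyl{[(2S,3R)-2-[4-(benzyloxy)-3-methoxyphenyl]-3-[(benzyloxy)methyl]-7-methoxy-2,3-dihydro-1-benzofuran-5-yl]methoxy}dimethylsilane
Conditions: NaH, BnBr, Bu4NI (cat.), THF/DMF, 0 °C to rt
Reagents that add atoms: benzyl bromide, BrCc1ccccc1
Why: Williamson benzylation of the primary alkoxide gives an ether with no acidic proton for the enolate of step 19, removable together with the aryl benzyl ethers at the end.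

Step 18
Reactants: 29 tert-butyl{[(2S,3R)-2-[4-(benzyloxy)-3-methoxyphenyl]-3-[(benzyloxy)methyl]-7-methoxy-2,3-dihydro-1-benzofuran-5-yl]methoxy}dimethylsilane
Product: 30 (2S,3R)-2-[4-(benzyloxy)-3-methoxyphenyl]-3-[(benzyloxy)methyl]-5-(bromomethyl)-7-methoxy-2,3-dihydro-1-benzofuran
Conditions: Ph3PBr2, CH2Cl2, 0 °C to rt
Reagents that add atoms: triphenylphosphine dibromide, BrP(Br)(c1ccccc1)(c1ccccc1)c1ccccc1
Why: Direct silyl ether to bromide interconversion (silyl transfer to bromide, alkoxyphosphonium formation, SN2 by bromide at the primary benzylic carbon), in which the benzyl ethers and the ring stereocenters are not engaged.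

**Union and endgame (steps 19–22)**

Step 19
Reactants: 18 (4R)-4-{4-(benzyloxy)-3-[(4R,5S)-4-[4-(benzyloxy)-3-methoxyphenyl]-2,2-dimethyl-1,3-dioxan-5-yl]-5-methoxybenzyl}dihydrofuran-2(3H)-one; 30 (2S,3R)-2-[4-(benzyloxy)-3-methoxyphenyl]-3-[(benzyloxy)methyl]-5-(bromomethyl)-7-methoxy-2,3-dihydro-1-benzofuran
Product: 32 (3R,4R)-4-{4-(benzyloxy)-3-[(4R,5S)-4-[4-(benzyloxy)-3-methoxyphenyl]-2,2-dimethyl-1,3-dioxan-5-yl]-5-methoxybenzyl}-3-{[(2S,3R)-2-[4-(benzyloxy)-3-methoxyphenyl]-3-[(benzyloxy)methyl]-7-methoxy-2,3-dihydro-1-benzofuran-5-yl]methyl}dihydrofuran-2(3H)-one, via lithium enolate 31 (not isolated)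
Conditions: LiN(SiMe3)2 (1.05 equiv), THF, −78 °C; then 30, DMPU, −78 to −40 °C
Reagents that add atoms: lithium hexamethyldisilazide, [Li]N([Si](C)(C)C)[Si](C)(C)C (lithium stays only in intermediate 31)
Why: Lactone enolate alkylation, in which the only acidic site of 18 is the lactone α-CH2 and the benzylic bromide approaches the enolate face anti to the C4 benzyl group, setting C3 as R (trans).

Step 20
Reactants: 32 (3R,4R)-4-{4-(benzyloxy)-3-[(4R,5S)-4-[4-(benzyloxy)-3-methoxyphenyl]-2,2-dimethyl-1,3-dioxan-5-yl]-5-methoxybenzyl}-3-{[(2S,3R)-2-[4-(benzyloxy)-3-methoxyphenyl]-3-[(benzyloxy)methyl]-7-methoxy-2,3-dihydro-1-benzofuran-5-yl]methyl}dihydrofuran-2(3H)-one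
Product: 33 (3R,4R)-4-{4-(benzyloxy)-3-[(1R,2S)-1-[4-(benzyloxy)-3-methoxyphenyl]-1,3-dihydroxypropan-2-yl]-5-methoxybenzyl}-3-{[(2S,3R)-2-[4-(benzyloxy)-3-methoxyphenyl]-3-[(benzyloxy)methyl]-7-methoxy-2,3-dihydro-1-benzofuran-5-yl]methyl}dihydrofuran-2(3H)-one
Conditions: PPTS (0.2 equiv), MeOH, rt
Reagents that add atoms: none
Why: Mild acid-catalysed transketalisation to methanol removes the acetonide; the ring B phenol is still benzylated, so the benzylic carbinol cannot cyclise onto it, and lactone and benzyl ethers are inert.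

Step 21
Reactants: 33 (3R,4R)-4-{4-(benzyloxy)-3-[(1R,2S)-1-[4-(benzyloxy)-3-methoxyphenyl]-1,3-dihydroxypropan-2-yl]-5-methoxybenzyl}-3-{[(2S,3R)-2-[4-(benzyloxy)-3-methoxyphenyl]-3-[(benzyloxy)methyl]-7-methoxy-2,3-dihydro-1-benzofuran-5-yl]methyl}dihydrofuran-2(3H)-one
Product: 34 (3R,4R)-4-{4-(benzyloxy)-3-[(2S)-1-[4-(benzyloxy)-3-methoxyphenyl]-3-hydroxy-1-oxopropan-2-yl]-5-methoxybenzyl}-3-{[(2S,3R)-2-[4-(benzyloxy)-3-methoxyphenyl]-3-[(benzyloxy)methyl]-7-methoxy-2,3-dihydro-1-benzofuran-5-yl]methyl}dihydrofuran-2(3H)-one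
Conditions: activated MnO2 (excess), CH2Cl2, rt
Reagents that add atoms: none
Why: Chemoselective benzylic oxidation, since MnO2 oxidises the electron-rich secondary benzylic alcohol but not the primary aliphatic one, under neutral conditions chosen to keep the new, enolisable α-aryl stereocenter (S) intact.

Step 22
Reactants: 34 (3R,4R)-4-{4-(benzyloxy)-3-[(2S)-1-[4-(benzyloxy)-3-methoxyphenyl]-3-hydroxy-1-oxopropan-2-yl]-5-methoxybenzyl}-3-{[(2S,3R)-2-[4-(benzyloxy)-3-methoxyphenyl]-3-[(benzyloxy)methyl]-7-methoxy-2,3-dihydro-1-benzofuran-5-yl]methyl}dihydrofuran-2(3H)-one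
Product: 35 (3R,4R)-4-{4-hydroxy-3-[(2S)-3-hydroxy-1-(4-hydroxy-3-methoxyphenyl)-1-oxopropan-2-yl]-5-methoxybenzyl}-3-{[(2S,3R)-2-(4-hydroxy-3-methoxyphenyl)-3-(hydroxymethyl)-7-methoxy-2,3-dihydro-1-benzofuran-5-yl]methyl}dihydrofuran-2(3H)-one (CNP0111438.1)
Conditions: H2 (1 atm), 10% Pd/C, EtOAc/EtOH, rt, stopped at full debenzylation
Reagents that add atoms: none
Why: Catalytic hydrogenolysis cleaves the three aryl benzyl ethers and the primary alkyl benzyl ether under neutral, non-enolising conditions, which should spare the electron-rich aryl ketone, the lactone and the slower-reacting ring benzylic C2–O1 bond.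

**Compound list**

1 | 5-bromovanillin | O=Cc1cc(Br)c(O)c(OC)c1 | starting material
2 | 4-(benzyloxy)-3-bromo-5-methoxybenzaldehyde | O=Cc1cc(Br)c(OCc2ccccc2)c(OC)c1 | intermediate
3 | dimethyl succinate | COC(=O)CCC(=O)OC | starting material
4 | (E)-4-[4-(benzyloxy)-3-bromo-5-methoxyphenyl]-3-(methoxycarbonyl)but-3-enoic acid | COC(=O)/C(CC(=O)O)=C/c1cc(Br)c(OCc2ccccc2)c(OC)c1 | intermediate
5 | (3R)-4-[4-(benzyloxy)-3-bromo-5-methoxyphenyl]-3-(methoxycarbonyl)butanoic acid | COC(=O)[C@H](Cc1cc(Br)c(OCc2ccccc2)c(OC)c1)CC(=O)O | intermediate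
6 | (3R)-4-[4-(benzyloxy)-3-bromo-5-methoxyphenyl]-3-(hydroxymethyl)butanoic acid (hydroxy acid, not isolated) | OC[C@H](Cc1cc(Br)c(OCc2ccccc2)c(OC)c1)CC(=O)O | intermediate
7 | (4R)-4-[4-(benzyloxy)-3-bromo-5-methoxybenzyl]dihydrofuran-2(3H)-one | O=C1C[C@@H](Cc2cc(Br)c(OCc3ccccc3)c(OC)c2)CO1 | intermediate
8 | (2-tert-butoxy-2-oxoethyl)zinc bromide | CC(C)(C)OC(=O)C[Zn]Br | starting material
9 | tert-butyl 2-[2-(benzyloxy)-3-methoxy-5-{[(3R)-5-oxooxolan-3-yl]methyl}phenyl]acetate | O=C1C[C@@H](Cc2cc(CC(=O)OC(C)(C)C)c(OCc3ccccc3)c(OC)c2)CO1 | intermediate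
10 | 2-[2-(benzyloxy)-3-methoxy-5-{[(3R)-5-oxooxolan-3-yl]methyl}phenyl]acetic acid | O=C1C[C@@H](Cc2cc(CC(=O)O)c(OCc3ccccc3)c(OC)c2)CO1 | intermediate
11 | (R)-4-benzyl-1,3-oxazolidin-2-one | O=C1N[C@H](Cc2ccccc2)CO1 | starting material
12 | mixed anhydride of acid 10 with pivalic acid (not isolated) | O=C1C[C@@H](Cc2cc(CC(=O)OC(=O)C(C)(C)C)c(OCc3ccccc3)c(OC)c2)CO1 | intermediate
13 | (4R)-4-benzyl-3-{[2-(benzyloxy)-3-methoxy-5-{[(3R)-5-oxooxolan-3-yl]methyl}phenyl]acetyl}-1,3-oxazolidin-2-one | O=C1C[C@@H](Cc2cc(CC(=O)N3[C@H](Cc4ccccc4)COC3=O)c(OCc5ccccc5)c(OC)c2)CO1 | intermediate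
14 | 4-(benzyloxy)-3-methoxybenzaldehyde | O=Cc1ccc(OCc2ccccc2)c(OC)c1 | starting material
15 | (Z)-dibutylboron enolate of imide 13 (not isolated) | CCCCB(CCCC)O/C(=C\c1cc(C[C@@H]2CC(=O)OC2)cc(OC)c1OCc1ccccc1)N1[C@H](Cc2ccccc2)COC1=O | intermediate
16 | (4R)-4-benzyl-3-[(2R,3R)-3-[4-(benzyloxy)-3-methoxyphenyl]-2-[2-(benzyloxy)-3-methoxy-5-{[(3R)-5-oxooxolan-3-yl]methyl}phenyl]-3-hydroxypropanoyl]-1,3-oxazolidin-2-one | O=C([C@H](c1cc(C[C@@H]2CC(=O)OC2)cc(OC)c1OCc1ccccc1)[C@@H](O)c1ccc(OCc2ccccc2)c(OC)c1)N1[C@H](Cc2ccccc2)COC1=O | intermediate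
17 | (4R)-4-{4-(benzyloxy)-3-[(1R,2S)-1-[4-(benzyloxy)-3-methoxyphenyl]-1,3-dihydroxypropan-2-yl]-5-methoxybenzyl}dihydrofuran-2(3H)-one | OC[C@H](c1cc(C[C@@H]2CC(=O)OC2)cc(OC)c1OCc1ccccc1)[C@@H](O)c1ccc(OCc2ccccc2)c(OC)c1 | intermediate
18 | (4R)-4-{4-(benzyloxy)-3-[(4R,5S)-4-[4-(benzyloxy)-3-methoxyphenyl]-2,2-dimethyl-1,3-dioxan-5-yl]-5-methoxybenzyl}dihydrofuran-2(3H)-one | CC1(C)OC[C@H](c2cc(C[C@@H]3CC(=O)OC3)cc(OC)c2OCc2ccccc2)[C@H](c2ccc(OCc3ccccc3)c(OC)c2)O1 | intermediate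
19 | 5-iodovanillin | O=Cc1cc(I)c(O)c(OC)c1 | starting material
20 | 4-(benzyloxy)-3-methoxybenzyl alcohol | OCc1ccc(OCc2ccccc2)c(OC)c1 | starting material
21 | 4-{[4-(benzyloxy)-3-methoxybenzyl]oxy}-3-iodo-5-methoxybenzaldehyde | O=Cc1cc(I)c(OCc2ccc(OCc3ccccc3)c(OC)c2)c(OC)c1 | intermediate
22 | (4-{[4-(benzyloxy)-3-methoxybenzyl]oxy}-3-iodo-5-methoxyphenyl)methanol | OCc1cc(I)c(OCc2ccc(OCc3ccccc3)c(OC)c2)c(OC)c1 | intermediate
23 | tert-butyl[(4-{[4-(benzyloxy)-3-methoxybenzyl]oxy}-3-iodo-5-methoxyphenyl)methoxy]dimethylsilane | CC(C)(C)[Si](C)(C)OCc1cc(I)c(OCc2ccc(OCc3ccccc3)c(OC)c2)c(OC)c1 | intermediate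
24 | ethyl diazoacetate | CCOC(=O)C=[N+]=[N-] | starting material
25 | ethyl 2-(2-{[4-(benzyloxy)-3-methoxybenzyl]oxy}-5-{[(tert-butyldimethylsilyl)oxy]methyl}-3-methoxyphenyl)-2-diazoacetate | CCOC(=O)C(=[N+]=[N-])c1cc(CO[Si](C)(C)C(C)(C)C)cc(OC)c1OCc1ccc(OCc2ccccc2)c(OC)c1 | intermediate
26 | ethyl (2S,3R)-2-[4-(benzyloxy)-3-methoxyphenyl]-5-{[(tert-butyldimethylsilyl)oxy]methyl}-7-methoxy-2,3-dihydro-1-benzofuran-3-carboxylate (cis ester, not isolated) | CC(C)(C)[Si](C)(C)OCc1cc(OC)c2c(c1)[C@@H](C(=O)OCC)[C@@H](c1ccc(OCc3ccccc3)c(OC)c1)O2 | intermediate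
27 | ethyl (2S,3S)-2-[4-(benzyloxy)-3-methoxyphenyl]-5-{[(tert-butyldimethylsilyl)oxy]methyl}-7-methoxy-2,3-dihydro-1-benzofuran-3-carboxylate (trans ester) | CC(C)(C)[Si](C)(C)OCc1cc(OC)c2c(c1)[C@H](C(=O)OCC)[C@@H](c1ccc(OCc3ccccc3)c(OC)c1)O2 | intermediate
28 | [(2S,3R)-2-[4-(benzyloxy)-3-methoxyphenyl]-5-{[(tert-butyldimethylsilyl)oxy]methyl}-7-methoxy-2,3-dihydro-1-benzofuran-3-yl]methanol | CC(C)(C)[Si](C)(C)OCc1cc(OC)c2c(c1)[C@H](CO)[C@@H](c1ccc(OCc3ccccc3)c(OC)c1)O2 | intermediate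
29 | tert-butyl{[(2S,3R)-2-[4-(benzyloxy)-3-methoxyphenyl]-3-[(benzyloxy)methyl]-7-methoxy-2,3-dihydro-1-benzofuran-5-yl]methoxy}dimethylsilane | CC(C)(C)[Si](C)(C)OCc1cc(OC)c2c(c1)[C@H](COCc1ccccc1)[C@@H](c1ccc(OCc3ccccc3)c(OC)c1)O2 | intermediate
30 | (2S,3R)-2-[4-(benzyloxy)-3-methoxyphenyl]-3-[(benzyloxy)methyl]-5-(bromomethyl)-7-methoxy-2,3-dihydro-1-benzofuran | BrCc1cc(OC)c2c(c1)[C@H](COCc1ccccc1)[C@@H](c1ccc(OCc3ccccc3)c(OC)c1)O2 | intermediate
31 | lithium enolate of lactone 18 (not isolated) | CC1(C)OC[C@H](c2cc(C[C@@H]3C=C(O[Li])OC3)cc(OC)c2OCc2ccccc2)[C@H](c2ccc(OCc3ccccc3)c(OC)c2)O1 | intermediate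
32 | (3R,4R)-4-{4-(benzyloxy)-3-[(4R,5S)-4-[4-(benzyloxy)-3-methoxyphenyl]-2,2-dimethyl-1,3-dioxan-5-yl]-5-methoxybenzyl}-3-{[(2S,3R)-2-[4-(benzyloxy)-3-methoxyphenyl]-3-[(benzyloxy)methyl]-7-methoxy-2,3-dihydro-1-benzofuran-5-yl]methyl}dihydrofuran-2(3H)-one | CC1(C)OC[C@H](c2cc(C[C@H]3COC(=O)[C@@H]3Cc3cc(OC)c4c(c3)[C@H](COCc3ccccc3)[C@@H](c3ccc(OCc5ccccc5)c(OC)c3)O4)cc(OC)c2OCc2ccccc2)[C@H](c2ccc(OCc3ccccc3)c(OC)c2)O1 | intermediate
33 | (3R,4R)-4-{4-(benzyloxy)-3-[(1R,2S)-1-[4-(benzyloxy)-3-methoxyphenyl]-1,3-dihydroxypropan-2-yl]-5-methoxybenzyl}-3-{[(2S,3R)-2-[4-(benzyloxy)-3-methoxyphenyl]-3-[(benzyloxy)methyl]-7-methoxy-2,3-dihydro-1-benzofuran-5-yl]methyl}dihydrofuran-2(3H)-one | OC[C@H](c1cc(C[C@H]2COC(=O)[C@@H]2Cc2cc(OC)c3c(c2)[C@H](COCc2ccccc2)[C@@H](c2ccc(OCc4ccccc4)c(OC)c2)O3)cc(OC)c1OCc1ccccc1)[C@@H](O)c1ccc(OCc2ccccc2)c(OC)c1 | intermediate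
34 | (3R,4R)-4-{4-(benzyloxy)-3-[(2S)-1-[4-(benzyloxy)-3-methoxyphenyl]-3-hydroxy-1-oxopropan-2-yl]-5-methoxybenzyl}-3-{[(2S,3R)-2-[4-(benzyloxy)-3-methoxyphenyl]-3-[(benzyloxy)methyl]-7-methoxy-2,3-dihydro-1-benzofuran-5-yl]methyl}dihydrofuran-2(3H)-one | COc1cc(C(=O)[C@H](CO)c2cc(C[C@H]3COC(=O)[C@@H]3Cc3cc(OC)c4c(c3)[C@H](COCc3ccccc3)[C@@H](c3ccc(OCc5ccccc5)c(OC)c3)O4)cc(OC)c2OCc2ccccc2)ccc1OCc1ccccc1 | intermediate
35 | (3R,4R)-4-{4-hydroxy-3-[(2S)-3-hydroxy-1-(4-hydroxy-3-methoxyphenyl)-1-oxopropan-2-yl]-5-methoxybenzyl}-3-{[(2S,3R)-2-(4-hydroxy-3-methoxyphenyl)-3-(hydroxymethyl)-7-methoxy-2,3-dihydro-1-benzofuran-5-yl]methyl}dihydrofuran-2(3H)-one (CNP0111438.1) | COc1cc(C(=O)[C@H](CO)c2cc(C[C@H]3COC(=O)[C@@H]3Cc3cc(OC)c4c(c3)[C@H](CO)[C@@H](c3ccc(O)c(OC)c3)O4)cc(OC)c2O)ccc1O | target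

**Count and risks**

Total step count: 22. Longest linear sequence: 14 steps (steps 1–10 and 19–22, from 5-bromovanillin).

Steps most likely to fail:

Step 15. The chiral carboxylate may discriminate the two enantiotopic ether hydrogens poorly, the carbene may add to electron-rich ring D or dimerise, and ethoxide may open the ring by β-elimination of the phenoxide instead of only epimerising C3. The fallback moves stereocontrol to a covalently bound auxiliary and forms the trans ester without alkoxide; it sets out from 23 and comes back at 28. Ethyl (S)-lactate and pyrrolidine give (S)-2-hydroxy-1-(pyrrolidin-1-yl)propan-1-one F1. Glyoxylic acid chloride p-toluenesulfonylhydrazone with PhNMe2 and then Et3N converts it into (S)-1-oxo-1-(pyrrolidin-1-yl)propan-2-yl diazoacetate F2. Coupling of 23 with F2 under Pd(PPh3)4/Ag2CO3/Et3N gives the lactamide aryldiazoacetate F3. Dirhodium tetrakis[N-(4-dodecylbenzenesulfonyl)prolinate], Rh2(DOSP)4 (whichever enantiomer favours the 2S series), in CH2Cl2 at low temperature should then give the trans (2S,3S) lactamide ester F4 by matched double stereodifferentiation, with DBU equilibration of any cis isomer. The auxiliary enantiomer is to be chosen as the matched one; S is drawn. LiAlH4 in THF cleaves the auxiliary reductively and gives 28.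

Step 14. Transfer of the silver diazoacetate to the hindered ortho-alkoxyaryl palladium may be slow, so that the diazo ester is consumed by palladium-carbene pathways before coupling. The fallback introduces the diazo group after the C–C coupling instead of during it; it sets out from 23 and comes back at 25. Coupling of 23 with (2-ethoxy-2-oxoethyl)zinc bromide under Pd(dba)2/P(t-Bu)3, as in step 5, gives ethyl 2-(2-{[4-(benzyloxy)-3-methoxybenzyl]oxy}-5-{[(tert-butyldimethylsilyl)oxy]methyl}-3-methoxyphenyl)acetate F5. Regitz diazo transfer with 4-acetamidobenzenesulfonyl azide and DBU in MeCN then gives 25.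

Step 21. Oxidation of the hindered carbinol may stall, and the new α-aryl-β-hydroxy ketone may enolise on the oxide surface, with loss of configuration, dehydration or retro-aldol loss of formaldehyde. The fallback secures selectivity by a protecting group and a buffered homogeneous oxidant instead of by reagent chemoselectivity; it sets out from 33 and comes back at 34. TBSCl/imidazole in CH2Cl2 at 0 °C silylates only the primary hydroxyl to give the mono-silyl ether of diol 33 F6. Dess–Martin periodinane with NaHCO3 in CH2Cl2 gives the silylated ketone F7. HF·pyridine in THF/pyridine at 0 °C removes the silyl group without base and gives 34.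

Further compounds
F1 | step 15 | (S)-2-hydroxy-1-(pyrrolidin-1-yl)propan-1-one | C[C@H](O)C(=O)N1CCCC1
F2 | step 15 | (S)-1-oxo-1-(pyrrolidin-1-yl)propan-2-yl diazoacetate | C[C@H](OC(=O)C=[N+]=[N-])C(=O)N1CCCC1
F3 | step 15 | (S)-1-oxo-1-(pyrrolidin-1-yl)propan-2-yl 2-(2-{[4-(benzyloxy)-3-methoxybenzyl]oxy}-5-{[(tert-butyldimethylsilyl)oxy]methyl}-3-methoxyphenyl)-2-diazoacetate | C[C@H](OC(=O)C(=[N+]=[N-])c1cc(CO[Si](C)(C)C(C)(C)C)cc(OC)c1OCc1ccc(OCc2ccccc2)c(OC)c1)C(=O)N1CCCC1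
F4 | step 15 | (S)-1-oxo-1-(pyrrolidin-1-yl)propan-2-yl (2S,3S)-2-[4-(benzyloxy)-3-methoxyphenyl]-5-{[(tert-butyldimethylsilyl)oxy]methyl}-7-methoxy-2,3-dihydro-1-benzofuran-3-carboxylate | CC(C)(C)[Si](C)(C)OCc1cc(OC)c2c(c1)[C@H](C(=O)O[C@@H](C)C(=O)N1CCCC1)[C@@H](c1ccc(OCc3ccccc3)c(OC)c1)O2
F5 | step 14 | ethyl 2-(2-{[4-(benzyloxy)-3-methoxybenzyl]oxy}-5-{[(tert-butyldimethylsilyl)oxy]methyl}-3-methoxyphenyl)acetate | CCOC(=O)Cc1cc(CO[Si](C)(C)C(C)(C)C)cc(OC)c1OCc1ccc(OCc2ccccc2)c(OC)c1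
F6 | step 21 | (3R,4R)-4-{4-(benzyloxy)-3-[(1R,2S)-1-[4-(benzyloxy)-3-methoxyphenyl]-3-[(tert-butyldimethylsilyl)oxy]-1-hydroxypropan-2-yl]-5-methoxybenzyl}-3-{[(2S,3R)-2-[4-(benzyloxy)-3-methoxyphenyl]-3-[(benzyloxy)methyl]-7-methoxy-2,3-dihydro-1-benzofuran-5-yl]methyl}dihydrofuran-2(3H)-one | CC(C)(C)[Si](C)(C)OC[C@H](c1cc(C[C@H]2COC(=O)[C@@H]2Cc2cc(OC)c3c(c2)[C@H](COCc2ccccc2)[C@@H](c2ccc(OCc4ccccc4)c(OC)c2)O3)cc(OC)c1OCc1ccccc1)[C@@H](O)c1ccc(OCc2ccccc2)c(OC)c1
F7 | step 21 | (3R,4R)-4-{4-(benzyloxy)-3-[(2S)-1-[4-(benzyloxy)-3-methoxyphenyl]-3-[(tert-butyldimethylsilyl)oxy]-1-oxopropan-2-yl]-5-methoxybenzyl}-3-{[(2S,3R)-2-[4-(benzyloxy)-3-methoxyphenyl]-3-[(benzyloxy)methyl]-7-methoxy-2,3-dihydro-1-benzofuran-5-yl]methyl}dihydrofuran-2(3H)-one | COc1cc(C(=O)[C@H](CO[Si](C)(C)C(C)(C)C)c2cc(C[C@H]3COC(=O)[C@@H]3Cc3cc(OC)c4c(c3)[C@H](COCc3ccccc3)[C@@H](c3ccc(OCc5ccccc5)c(OC)c3)O4)cc(OC)c2OCc2ccccc2)ccc1OCc1ccccc1
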